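## Structural features

The target is a eudesmane: a trans-fused decalin in which ring A (C1–C5, C10) and ring B (C5–C10) share the C5–C10 bond, with methyl groups on C10 and C4. Four stereocentres stand in a row, C3 (R), C4 (S), C5 (R) and C10 (R). The C3 ester oxygen is axial (3α) and cis to the equatorial tertiary hydroxyl on C4 (4α); the C4 methyl is axial and 1,3-diaxial to the C10 methyl; H5 is α. Ring B holds a C6=C7–C8=O enone whose α carbon C7 carries a 2-hydroxyprop-2-yl group (C11), and C9 is a plain methylene. The fragile groups are the 3-methylbut-2-enoate (base-labile, prone to deconjugation), the tertiary C4 alcohol (elimination in strong acid) and the C11 carbinol, an aldol-type unit on the enone that can dehydrate or undergo retro-aldol cleavage. The real difficulty is the cis-3,4-dioxygen pair on a trans ring fusion, with one oxygen tertiary and only the secondary one acylated, in a single enantiomer. The key step uses the fact that the shared C5–C10 bond and the C4–O bond cis to the C3 ester oxygen are what remains when a germacra-1(10),4-diene is protonated at C1, closes from C5 to C10, and has its C4 cation trapped by an acyloxy group on C3. The 7(11)-en-8-one of the germacrane is one ene reaction away from ring B of the target.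

## Logic of the disconnections

10 to 8. The C11–O bond is cut and the alkene is moved back from C6=C7 to C7=C11, with hydrogen returned to C6. The 11-hydroxy-6-en-8-one is the ene product of a 7(11)-en-8-one with oxygen, so this removes the most sensitive group and leaves a ring B that the terpene starting material already contains. The forward step, through 9, must put oxygen on C11 while taking H6, and must spare the ester alkene.

8 to 6. The C5–C10 bond and the C4–O bond are cut. Both rings and three stereocentres (C4, C5, C10) disappear, leaving a ten-membered ring with one stereocentre. 6 already carries the ester that 10 needs, so the participating group is not exchanged afterwards. The forward step, through 7, must protonate C1 and not C5, must choose one of the two enantiomeric folds of the ring, and must end by ester capture and not by proton loss.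

6 to 4 and 5. The acyl C–O bond is cut. Esterifying before ring closure avoids a later selective acylation of a diol and puts the participating group in place. The forward step must not deconjugate the acyl group or disturb the allylic stereocentre.

4 to 3. The C3 carbinol is taken back to the ketone, which removes the last stereocentre and gives an achiral precursor. The alcohol and any enone from the oxidation then converge on 3, and C3 is set by a catalyst. The forward step must discriminate the two faces of the C3 carbonyl and leave the C8 carbonyl alone.

3 to 1. The C3 oxygen is removed, leaving a C15 terpene that already has every carbon, both E alkenes and the enone. The forward step, through 2, must oxidise C3 among several allylic positions; this is the weakest point in the approach to 6 and is treated as such below.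

## Other disconnections considered

Alternative 1: The cut is C9–C10. The phenol A1 carries a 2-methylidene allylic carbonate on a meta side chain. Pd2(dba)3 with a chiral bisphosphine would ionise the carbonate, and the para carbon of the phenolate (C10, already bearing its methyl) would attack the π-allyl terminus C9 to give the dienone A2.
- In its favour: the quaternary centre is set by a catalyst in a well-studied reaction class, and A1 is a simple aromatic compound.
- Against it here: A2 holds one of the four stereocentres. Ring A would need conjugate reduction, reductive setting of H5 across the tetrasubstituted C4=C5 bond, oxygenation at C4 and a stereoselective C3 reduction. Ring B would need cleavage of the methylidene group to the C8 carbonyl, the whole C11 unit and the C6=C7 bond.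
- Comparison: on the origin of absolute configuration and on access to the precursor this plan is the better one, since the chosen route depends on a C–H oxidation of uncertain site selectivity. On mechanism the two are about equal, because C- against O-allylation and para against ortho attack are no harder to control than the fold selection of the chosen key step. On structure and step economy the chosen plan is well ahead: it forms both rings and three stereocentres in one step from a terpene holding all fifteen carbons.

Alternative 2: The cut is C3–C4. SmI2 would reduce the aldehyde of the keto aldehyde A3 to a ketyl that adds to the samarium-bound methyl ketone, closing ring A as the cis-diol A4.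
- In its favour: chelated ketyl–carbonyl coupling is a dependable way to cis-1,2-diols in six-membered rings.
- Against it here: A3 must already hold the C10 quaternary centre and the trans C5 centre, so a separate asymmetric construction is needed first. The sense of the new diol relative to ring B rests only on the axial methyl. Ring B arrives as a ketal without C11–C13 and without the enone, and the ester must be put on afterwards.
- Comparison: on the reliability of the cis-3,4-diol this plan is the better one, since the chosen step needs neighbouring-group capture to beat proton loss. On structure it builds one ring and two stereocentres against two rings and three. On step economy it is clearly longer.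

Alternative 3: The cut is C4–C5, as a ring expansion. Al(Ot-Bu)3 would chelate the hydroxyl and acetyl oxygens of the trans-hydrindane ketol A5; C5 would migrate from C3 to the acetyl carbon to give the six-membered ketol A6.
- In its favour: the syn-periplanar chelate fixes the C4 configuration, and the five-to-six ring change drives the reaction.
- Against it here: a trans-hydrindane with an angular methyl and a tertiary ketol of defined configuration is itself hard to make. Migration of C2 in place of C5 would give a regioisomer, and the rearrangement is reversible. The C3 ketone then needs an axial-selective reduction, and ring B is as bare as in Alternative 2.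
- Comparison: on fixing the tertiary C4 carbinol this plan is the equal of the chosen one. On mechanism it avoids the conformational question of a ten-membered ring. On structure and step economy it is the weakest of the three, because the key step creates only one stereocentre after a long preparation.

Key step: step 4

Remark (assumption): germacrane numbering (C1=C10, C4=C5, C7=C11, C8=O) is used for the ten-membered ring and eudesmane numbering after ring closure. The E,E geometry and the 3R centre of 6 were checked to map onto 3R,4S,5R,10R in 8 and 10, so no structure needed correction.

## Steps

Step 1
Reactants: 1 germacrone [(1(10)E,4E)-germacra-1(10),4,7(11)-trien-8-one]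
Product: 3 3-oxogermacrone [(1(10)E,4E)-germacra-1(10),4,7(11)-triene-3,8-dione], via racemic 3-hydroxygermacrone 2 (not isolated)
Conditions: SeO2 (0.5 equiv), t-BuOOH (3 equiv), CH2Cl2, 0 °C to rt; filtration through Celite; then MnO2 (15 equiv), CH2Cl2, rt
Reagents that add atoms: selenium dioxide, O=[Se]=O; tert-butyl hydroperoxide, CC(C)(C)OO
Why: SeO2/t-BuOOH allylic oxidation (ene reaction, then [2,3]-sigmatropic shift) should engage the more electron-rich C4=C5 bond, and the usual rule for trisubstituted alkenes (attack on the E-disposed methylene of the disubstituted carbon) points to C3, the sigmatropic step restoring the E alkene. MnO2 oxidises allylic alcohols selectively, so 2 and any enone formed directly converge on achiral 3; no stereocentre is carried forward.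

Step 2
Reactants: 3 3-oxogermacrone
Product: 4 (3R)-3-hydroxygermacrone [(3R,1(10)E,4E)-3-hydroxygermacra-1(10),4,7(11)-trien-8-one]
Conditions: (S)-Me-CBS oxazaborolidine, C18H20BNO (0.2 equiv), catecholborane (1.5 equiv), toluene, -78 °C; then MeOH, aq. NaHCO3
Reagents that add atoms: none
Why: Corey–Bakshi–Shibata reduction: the C3 carbonyl binds the oxazaborolidine boron anti to its larger flank, the methyl-bearing alkenyl carbon C4, and hydride is delivered to the face that gives the R carbinol, by the model that turns acetophenone into (R)-1-phenylethanol with the S catalyst. The C3 carbonyl of the trisubstituted enone should react well before the hindered C8 carbonyl next to the tetrasubstituted alkene, and catecholborane at -78 °C should leave the alkenes alone.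

Step 3
Reactants: 4 (3R)-3-hydroxygermacrone; 5 3-methylbut-2-enoyl chloride
Product: 6 (3R)-3-(3-methylbut-2-enoyloxy)germacrone [(3R,1(10)E,4E)-8-oxogermacra-1(10),4,7(11)-trien-3-yl 3-methylbut-2-enoate]
Conditions: pyridine (3 equiv), 4-(dimethylamino)pyridine (0.1 equiv), CH2Cl2, 0 °C
Reagents that add atoms: none
Why: Acylation of a secondary allylic alcohol with an acid chloride under nucleophilic catalysis; pyridine in place of a trialkylamine keeps the acid chloride from passing through the vinylketene that leads to the deconjugated 3-methylbut-3-enoate. The C3–O bond is not broken, so the R configuration is kept.

Step 4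
Reactants: 6 (3R)-3-(3-methylbut-2-enoyloxy)germacrone
Product: 8 (3R,4S,5R,10R)-3α-(3-methylbut-2-enoyloxy)-4α-hydroxyeudesm-7(11)-en-8-one (4β-methyl, 5α-H, 10β-methyl), via cis-fused dioxolanium ion 7 (not isolated)
Conditions: TsOH·H2O (1.1 equiv), MeNO2, -20 °C to 0 °C; then sat. aq. NaHCO3
Reagents that add atoms: water, O
Why: This is the acid-induced transannular cation–olefin cyclization of a germacra-1(10),4-diene, the known path from germacrone to eudesm-7(11)-en-8-ones, ended here by neighbouring-group capture of the kind that operates in Woodward–Prévost dioxolanium chemistry. Protonation at C1 of the C1=C10 bond (C4=C5 is deactivated by the allylic acyloxy group) gives the tertiary C10 cation, which C5 attacks across the ring; this one C5–C10 bond is a 6-endo-trig closure for ring A and a 6-exo-trig closure for ring B. The charge arriving at C4 is taken by the carbonyl oxygen of the C3 ester in a 5-exo closure to the cis-fused dioxolanium ion 7, and water adds to its central carbon to give an orthoacid that should collapse with the acyl group on the secondary, axial oxygen, the usual outcome for acyloxonium ions on six-membered rings. C10 and C5 are set by the chair–chair fold of the E,E-diene with both vinylic methyls on one face: anti addition across each E alkene gives the 10β-methyl and the 5α-hydrogen, hence the trans fusion. C4 is set by the ester, which can bond only on the face of C4 anti to the incoming C10 and cis to its own C3–O bond, leaving the 4β-methyl axial and the 4α-oxygen equatorial. The step needs a choice between the two enantiomeric folds of the ring; the 3R centre should secure it, because only the fold with the ester pseudoaxial on the α face, anti to C15, lets the carbonyl reach C4 in a cis-fused five-membered ring, whereas the other fold would demand a strained trans-fused ion. It also needs protonation at C1 in preference to ionization of the allylic ester, which the low temperature, the weakly ionizing solvent and the near-stoichiometric acid favour.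

Step 5
Reactants: 8 (3R,4S,5R,10R)-3α-(3-methylbut-2-enoyloxy)-4α-hydroxyeudesm-7(11)-en-8-one
Product: 10 (3R,4S,5R,10R)-3α-(3-methylbut-2-enoyloxy)-4α,11-dihydroxyeudesm-6-en-8-one (the target), via 11-hydroperoxide 9 (not isolated)
Conditions: O2, 5,10,15,20-tetraphenylporphyrin (1 mol %), visible light, CH2Cl2, 0 °C; then PPh3 (1.2 equiv), 0 °C to rt
Reagents that add atoms: dioxygen, O=O
Why: Schenck ene reaction of singlet oxygen with an s-cis α,β-unsaturated ketone, which takes the allylic hydrogen from the group geminal to the carbonyl on the α carbon (H6) and places oxygen on the β carbon (C11), moving the alkene to C6=C7 in conjugation with C8=O; PPh3 then reduces the tertiary hydroperoxide to the alcohol. C11 bears two methyls and is not a stereocentre, C3, C4, C5 and C10 are untouched, and the tetrasubstituted enone should outpace the electron-poor trisubstituted alkene of the ester.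

## Compound list

1 | germacrone, (1(10)E,4E)-germacra-1(10),4,7(11)-trien-8-one | C/C1=C\CC(=C(C)C)C(=O)C/C(C)=C/CC1 | starting material
2 | racemic 3-hydroxygermacrone (not isolated) | OC1C/C=C(C)/CC(=O)C(=C(C)C)C/C=C1\C | intermediate
3 | 3-oxogermacrone, (1(10)E,4E)-germacra-1(10),4,7(11)-triene-3,8-dione | O=C1C/C=C(C)/CC(=O)C(=C(C)C)C/C=C1\C | intermediate
4 | (3R)-3-hydroxygermacrone | O[C@@H]1C/C=C(C)/CC(=O)C(=C(C)C)C/C=C1\C | intermediate
5 | 3-methylbut-2-enoyl chloride | CC(C)=CC(=O)Cl | starting material
6 | (3R)-3-(3-methylbut-2-enoyloxy)germacrone | CC(C)=CC(=O)O[C@@H]1C/C=C(C)/CC(=O)C(=C(C)C)C/C=C1\C | intermediate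
7 | cis-fused 2-(2-methylprop-1-enyl)-1,3-dioxolan-2-ylium ion spanning O3 and O4 of (3R,4S,5R,10R)-eudesm-7(11)-en-8-one (cation, not isolated) | CC(C)=CC(=[O+]3)O[C@@H]1CC[C@]2(C)CC(=O)C(=C(C)C)C[C@H]2[C@@]13C | intermediate
8 | (3R,4S,5R,10R)-3α-(3-methylbut-2-enoyloxy)-4α-hydroxyeudesm-7(11)-en-8-one | CC(C)=CC(=O)O[C@@H]1CC[C@]2(C)CC(=O)C(=C(C)C)C[C@H]2[C@]1(C)O | intermediate
9 | (3R,4S,5R,10R)-3α-(3-methylbut-2-enoyloxy)-4α-hydroxy-11-hydroperoxyeudesm-6-en-8-one (not isolated) | CC(C)=CC(=O)O[C@@H]1CC[C@]2(C)CC(=O)C(C(C)(C)OO)=C[C@H]2[C@]1(C)O | intermediate
10 | (3R,4S,5R,10R)-3α-(3-methylbut-2-enoyloxy)-4α,11-dihydroxyeudesm-6-en-8-one | CC(C)=CC(=O)O[C@@H]1CC[C@]2(C)CC(=O)C(C(C)(C)O)=C[C@H]2[C@]1(C)O | target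

## Step count and least certain steps

Total step count: 5. Longest linear sequence: 5 steps (1 to 3 to 4 to 6 to 8 to 10).

Step 4 (key step). The most likely failures are:
- loss of neighbouring-group control, so that the C4 cation loses a proton from C3 or C15, or is captured from outside, after cyclization through the fold with the ester pseudoequatorial;
- misdirected protonation at C5, with the ester assisting hydration of C4=C5 and no ring closure;
- ionization or 1,3-shift of the allylic ester in the acidic medium.

All three arise because an ester carbonyl is only a moderate internal nucleophile and sits on an allylic carbon. The fallback gives the capture role to a carbonate and postpones the senecioylation. It sets out from 4: methyl chloroformate and pyridine would give the methyl carbonate F1. The same acid treatment should close the ring with the carbonate carbonyl on C4 and, after loss of methanol from the hydrated ion, give the cis-fused cyclic carbonate F2. K2CO3 in methanol would free the 3α,4α-diol F3. Acylation with 5 under the conditions of step 3 should go only to the secondary hydroxyl, and the route is rejoined at 8.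

Step 1. The most likely failure is misdirected site selectivity: ene attack at the vinylic methyls C15 and C14 (with E to Z isomerization of the ring alkene), or at the C1=C10 bond, in place of the ring methylene C3. In an (E)-cyclodecene the C3–H bonds lie near the alkene plane and overlap poorly with the π bond in the ene transition state, whereas a methyl group can always align. This is how related medium-ring E-alkenes are known to behave, so the step is the weakest of the preparative ones. The fallback hands the site selection to an enzyme: a panel of cytochrome P450 monooxygenases (engineered bacterial variants in whole cells with glucose-driven cofactor recycling) would be screened on 1 for hydroxylation at C3, a position that plant enzymes of this class are known to hydroxylate in germacra-1(10),4-dienes. It sets out from 1; any C3 alcohol found, of either configuration, would be oxidised with MnO2 and the route rejoined at 3, so no new compound arises (F0).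

Step 5. The most likely failures are competing ene reaction at the methyls of the ester alkene, hydrogen abstraction from C12 or C13 leading to a deconjugated 7-hydroperoxide, and acid-triggered cleavage of the allylic hydroperoxide before reduction. The fallback builds the C11 carbinol by reduction instead of by an ene reaction. It sets out from 8: nucleophilic epoxidation (t-BuOOH, DBU, CH2Cl2) would give the 7,11-epoxy ketone F4 (either C7 epimer). SmI2 in THF/MeOH at -78 °C should cleave the C7–O bond to the β-hydroxy ketone F5. Dehydrogenation with IBX and 4-methoxypyridine N-oxide in DMSO at rt can only occur towards C6, because C10 bears no hydrogen, and would rejoin the route at 10.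

Step 2. The most likely failures are reduction at the C8 carbonyl and poor facial selectivity, since both flanks of the C3 carbonyl are ring carbons of a flexible macrocycle. The fallback replaces asymmetric reduction by kinetic resolution. It sets out from 2, isolated after the first half of step 1: immobilised Candida antarctica lipase B with vinyl acetate should acylate the R alcohol preferentially (the enantiomer whose larger, higher-priority flank is the alkenyl carbon), giving the (R)-acetate F6. After separation from the unreacted S alcohol, K2CO3 in methanol would rejoin the route at 4. The S alcohol can be returned to 3 with MnO2.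

## Further compounds

F1 | step 4 | (3R)-3-(methoxycarbonyloxy)germacrone | COC(=O)O[C@@H]1C/C=C(C)/CC(=O)C(=C(C)C)C/C=C1\C
F2 | step 4 | (3R,4S,5R,10R)-3α,4α-carbonyldioxyeudesm-7(11)-en-8-one (cis-fused cyclic carbonate) | O=C3O[C@@H]1CC[C@]2(C)CC(=O)C(=C(C)C)C[C@H]2[C@]1(C)O3
F3 | step 4 | (3R,4S,5R,10R)-3α,4α-dihydroxyeudesm-7(11)-en-8-one | O[C@@H]1CC[C@]2(C)CC(=O)C(=C(C)C)C[C@H]2[C@]1(C)O
F0 | step 1 | none | none
F4 | step 5 | (3R,4S,5R,10R)-7,11-epoxy-3α-(3-methylbut-2-enoyloxy)-4α-hydroxyeudesman-8-one (C7 epimers) | CC(C)=CC(=O)O[C@@H]1CC[C@]2(C)CC(=O)C3(OC3(C)C)C[C@H]2[C@]1(C)O
F5 | step 5 | (3R,4S,5R,10R)-3α-(3-methylbut-2-enoyloxy)-4α,11-dihydroxyeudesman-8-one (C7 epimers) | CC(C)=CC(=O)O[C@@H]1CC[C@]2(C)CC(=O)C(C(C)(C)O)C[C@H]2[C@]1(C)O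
F6 | step 2 | (3R)-3-acetoxygermacrone | CC(=O)O[C@@H]1C/C=C(C)/CC(=O)C(=C(C)C)C/C=C1\C
A1 | alternative 1 | 4-(3-hydroxy-2,6-dimethylphenyl)-2-methylidenebutyl methyl carbonate | COC(=O)OCC(=C)CCc1c(C)ccc(O)c1C
A2 | alternative 1 | 8-methylidene bicyclic 1,4-dien-3-one with C4 and C10 methyls (10β-methyl) | O=C1C=C[C@]2(C)CC(=C)CCC2=C1C
A3 | alternative 2 | 3,4-seco keto aldehyde: trans-2-acetyl-1-methyl-1-(3-oxopropyl)cyclohexane with 5,5-ethylenedioxy group | O=CCC[C@]1(C)CC2(OCCO2)CC[C@H]1C(C)=O
A4 | alternative 2 | 3α,4α-dihydroxy-4β-methyl trans-decalin with C8 ethylene ketal | O[C@@H]1CC[C@]2(C)CC3(OCCO3)CC[C@H]2[C@]1(C)O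
A5 | alternative 3 | trans-hydrindane ketol: 3β-acetyl-3α-hydroxy five-membered ring fused at C5–C10, with C8 ethylene ketal | CC(=O)[C@@]1(O)CC[C@]2(C)CC3(OCCO3)CC[C@H]21
A6 | alternative 3 | 4α-hydroxy-4β-methyl-3-oxo trans-decalin with C8 ethylene ketal | O=C1CC[C@]2(C)CC3(OCCO3)CC[C@H]2[C@]1(C)O
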